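**Plan**

1. Numbering used throughout (Lycopodium convention): cyclohexane A = C7–C8–C15(Me,OAc)–C14–C13(OAc)–C12; cyclopentanone B = C12–C4–C5(=O)–C6–C7; azonine = C12–C11–C10–C9–N–C1–C2–C3=C4.
2. Retrosynthetic cuts, in order: N–Boc; C5=O (from an allylic CH2); C3=C4 (carbonyl coupling, which opens the azonine); C15–O (epoxide of C14=C15); C12–C13 and C7–C8 (Diels–Alder); C11–C12 (B-alkyl Suzuki); N–C1 (N-alkylation).
3. Forward: ring B is bought as cyclopentenone, ring A is fused on by Diels–Alder, and the nine-membered azonine is closed last by McMurry coupling of the C4 ketone with a C3 aldehyde on the nitrogen chain.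
4. Enabling feature: C4, the atom shared by ring B and the azonine, sits next to the quaternary C12. A C4 ketone first activates C12=C7 as dienophile, then becomes the exocyclic C3=C4 alkene; because C12 has no hydrogen, the only allylic CH2 on the substituted alkene end is C5, so allylic oxidation returns the carbonyl one carbon over.
5. Stereochemistry: one catalytic enantioselective Diels–Alder sets C7, C12 and C13 together (catalyst face, endo rule, cis addition); C15 is relayed from C13 by OH-directed epoxidation and SN2 hydride opening.

Key step: step 8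

Assumption: the prolinol-derived oxazaborolidinium antipode in step 5 is the one that leads to the enantiomer drawn, and the minor (Z)-isomer of diene 9 is taken not to react.

**Route**

Step 1
Reactants: 1 cyclopent-2-en-1-one
Product: 2 2-iodocyclopent-2-en-1-one
Conditions: I2, pyridine, CH2Cl2, 0 °C → rt
Reagents that add atoms: iodine II
Why: Pyridine adds to the β-carbon, the enolate is iodinated at the α-carbon and pyridine is eliminated (α-iodination of an enone by addition–elimination), which should give only the α-iodoenone.

Step 2
Reactants: 3 tert-butyl N-allylcarbamate; 4 (3-bromopropoxy)(tert-butyl)dimethylsilane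
Product: 5 tert-butyl N-allyl-N-[3-(tert-butyldimethylsilyloxy)propyl]carbamate
Conditions: NaH, Bu4NI (cat.), DMF, 0 °C → rt
Reagents that add atoms: none
Why: The sodium salt of the carbamate is alkylated by the primary bromide (SN2 N-alkylation), forming the N–C1 bond.

Step 3
Reactants: 5 tert-butyl N-allyl-N-[3-(tert-butyldimethylsilyloxy)propyl]carbamate; 2 2-iodocyclopent-2-en-1-one
Product: 7 tert-butyl N-[3-(tert-butyldimethylsilyloxy)propyl]-N-[3-(5-oxocyclopent-1-en-1-yl)propyl]carbamate, via B-alkyl-9-BBN adduct 6 (not isolated)
Conditions: 9-BBN, THF, rt; then 2, PdCl2(dppf) (cat.), AsPh3, Cs2CO3, DMF/H2O, rt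
Reagents that add atoms: none
Why: 9-BBN hydroborates the terminal alkene at its terminal carbon and the B-alkyl group is transferred to the α-iodoenone (B-alkyl Suzuki–Miyaura coupling), forming the C11–C12 bond without touching carbamate or silyl ether.

Step 4
Reactants: 8 3-methylbut-2-enal
Product: 9 (E)-triisopropyl[(3-methylbuta-1,3-dien-1-yl)oxy]silane
Conditions: TIPSOTf, Et3N, Et2O, 0 °C → rt
Reagents that add atoms: triisopropylsilyl trifluoromethanesulfonate CC(C)[Si](C(C)C)(C(C)C)OS(=O)(=O)C(F)(F)F
Why: O-silylation of the enal followed by γ-deprotonation (vinylogous enolisation) should give the 1-silyloxy-1,3-diene, mainly as the E isomer for steric reasons.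

Step 5
Reactants: 7 tert-butyl N-[3-(tert-butyldimethylsilyloxy)propyl]-N-[3-(5-oxocyclopent-1-en-1-yl)propyl]carbamate; 9 (E)-triisopropyl[(3-methylbuta-1,3-dien-1-yl)oxy]silane
Product: 10 cis-fused Diels–Alder adduct (C4 ketone, C14=C15 alkene, 13-OTIPS cis to C4 and trans to the C11 chain, H-7 cis to the C11 chain, chain = (CH2)3N(Boc)(CH2)3OTBS on C12)
Conditions: chiral oxazaborolidinium triflimide [from α,α-diphenylprolinol, o-tolylboroxine, Tf2NH] (20 mol %, the antipode that gives 10), CH2Cl2, −78 → −40 °C
Reagents that add atoms: none
Why: Lewis-acid-catalysed enantioselective Diels–Alder reaction: the 1-silyloxy and 3-methyl donors make C8 the nucleophilic diene terminus, which bonds to the β-carbon C7; the endo transition state places C13–OTIPS cis to the C4 carbonyl; suprafacial addition gives the cis ring fusion with quaternary C12; and the chiral Lewis acid shields one enone face, fixing the absolute configuration of C7, C12 and C13 in one event.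

Step 6
Reactants: 10 Diels–Alder adduct
Product: 11 primary alcohol (chain = (CH2)3N(Boc)(CH2)3OH, otherwise as 10)
Conditions: PPTS, MeOH, rt
Reagents that add atoms: none
Why: Acid-catalysed methanolysis should cleave the unhindered primary TBS ether much faster than the hindered secondary TIPS ether (selective desilylation).

Step 7
Reactants: 11 primary alcohol
Product: 12 keto aldehyde (C4 ketone, C3 aldehyde on the N-chain)
Conditions: Dess–Martin periodinane, NaHCO3, CH2Cl2, 0 °C → rt
Reagents that add atoms: none
Why: Dess–Martin oxidation converts the primary alcohol into the aldehyde under buffered conditions that leave ketone, carbamate and silyl ether untouched.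

Step 8
Reactants: 12 keto aldehyde
Product: 13 N-Boc tricyclic azonine with C3=C4 alkene (C2 cis to C12), 13-OTIPS and C14=C15
Conditions: TiCl3(DME)1.5, Zn–Cu, DME, reflux; 12 added by syringe pump (high dilution)
Reagents that add atoms: none
Why: Low-valent titanium reduces the C4 ketone and the C3 aldehyde to titanium-bound ketyls that couple to a titanium pinacolate, which is deoxygenated on the metal to the C3=C4 alkene (McMurry coupling); the closest known reaction type is the intramolecular keto-aldehyde McMurry cyclisation to medium-ring cycloalkenes. The nine-membered azonine is closed by this reductive carbonyl–carbonyl coupling (C3–C4 bond formation, then loss of both oxygens), a mode that copes with medium-ring strain because both ends are held on titanium. No stereocentre is formed; the ring size allows only the in-ring cis alkene (C2 cis to C12), which is the geometry of the target enone. The step needs intramolecular coupling to outrun aldehyde–aldehyde dimerisation; slow addition at high dilution and the placement of both chains on the adjacent atoms C12 and C4 of the rigid cis-hydrindane should secure this. Only ketone and aldehyde are reducible here, so carbamate, silyl ether and the trisubstituted C14=C15 alkene should survive. The ketone that activated the dienophile is removed in this step, and its oxygen is returned at C5 in step 13.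

Step 9
Reactants: 13 N-Boc tricyclic azonine (13-OTIPS)
Product: 14 allylic alcohol (13-OH)
Conditions: TBAF, THF, rt → 40 °C
Reagents that add atoms: none
Why: Fluoride cleaves the silyl ether (desilylation) and frees the allylic C13 alcohol needed to direct the next step.

Step 10
Reactants: 14 allylic alcohol
Product: 15 14,15-epoxy-13-ol (epoxide oxygen syn to 13-OH)
Conditions: VO(acac)2 (cat.), t-BuOOH (1.1 equiv), CH2Cl2, 0 °C → rt
Reagents that add atoms: tert-butyl hydroperoxide CC(C)(C)OO
Why: Hydroxyl-directed vanadium-catalysed epoxidation delivers oxygen from the vanadate ester of the C13 alcohol to the same face of the adjacent C14=C15 bond, setting C14 and C15, while the merely homoallylic C3=C4 alkene should react much more slowly.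

Step 11
Reactants: 15 epoxy alcohol
Product: 16 cis-13,15-diol (tertiary 15-OH, 15-methyl trans to both hydroxyls)
Conditions: LiEt3BH, THF, 0 °C → rt
Reagents that add atoms: none
Why: SN2 hydride opening of the epoxide at the less substituted C14 leaves the C15–O bond intact, so the tertiary alcohol should form cis to the C13 hydroxyl (regioselective reductive epoxide opening).

Step 12
Reactants: 16 cis-13,15-diol
Product: 17 13,15-diacetate
Conditions: Ac2O, DMAP, Et3N, CH2Cl2, rt → 40 °C
Reagents that add atoms: acetic anhydride CC(=O)OC(C)=O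
Why: DMAP-catalysed acylation esterifies the secondary alcohol and, on warming, the tertiary one, while the carbamate nitrogen cannot be acylated.

Step 13
Reactants: 17 13,15-diacetate
Product: 18 5-hydroxy diacetate (allylic alcohol, both C5 epimers)
Conditions: SeO2 (0.5 equiv), t-BuOOH, CH2Cl2, rt
Reagents that add atoms: selenium dioxide O=[Se]=O (catalytic oxygen carrier); tert-butyl hydroperoxide CC(C)(C)OO
Why: Selenium dioxide allylic oxidation (ene reaction, then [2,3]-sigmatropic shift) attacks the allylic CH2 on the more substituted alkene carbon, and since C12 carries no hydrogen this can only be C5; the C3=C4 bond returns to its place and the new C5 carbinol centre is erased in step 14.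

Step 14
Reactants: 18 5-hydroxy diacetate
Product: 19 N-Boc enone (N-Boc derivative of the target)
Conditions: Dess–Martin periodinane, NaHCO3, CH2Cl2, rt
Reagents that add atoms: none
Why: Dess–Martin oxidation of the allylic alcohol should give the conjugated enone without moving the alkene.

Step 15
Reactants: 19 N-Boc enone
Product: 21 target amine, via trimethylsilyl carbamate 20 (not isolated)
Conditions: TMSOTf, 2,6-lutidine, CH2Cl2, 0 °C; then MeOH; aq. NaHCO3
Reagents that add atoms: none
Why: TMSOTf silylates the Boc carbonyl, tert-butyl cation is lost to give the silyl carbamate, and methanol releases the free secondary amine with loss of CO2 (silyl-triflate-mediated Boc cleavage), conditions chosen to spare the tertiary acetate and the enone.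

**Compound list**

1 | cyclopent-2-en-1-one | O=C1C=CCC1 | starting material
2 | 2-iodocyclopent-2-en-1-one | O=C1CCC=C1I | intermediate
3 | tert-butyl N-allylcarbamate | C=CCNC(=O)OC(C)(C)C | starting material
4 | (3-bromopropoxy)(tert-butyl)dimethylsilane | BrCCCO[Si](C)(C)C(C)(C)C | starting material
5 | tert-butyl N-allyl-N-[3-(tert-butyldimethylsilyloxy)propyl]carbamate | C=CCN(C(=O)OC(C)(C)C)CCCO[Si](C)(C)C(C)(C)C | intermediate
6 | B-alkyl-9-BBN adduct: tert-butyl N-[3-(9-borabicyclo[3.3.1]nonan-9-yl)propyl]-N-[3-(tert-butyldimethylsilyloxy)propyl]carbamate | CC(C)(C)OC(=O)N(CCCB1C2CCCC1CCC2)CCCO[Si](C)(C)C(C)(C)C | intermediate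
7 | tert-butyl N-[3-(tert-butyldimethylsilyloxy)propyl]-N-[3-(5-oxocyclopent-1-en-1-yl)propyl]carbamate | O=C1CCC=C1CCCN(C(=O)OC(C)(C)C)CCCO[Si](C)(C)C(C)(C)C | intermediate
8 | 3-methylbut-2-enal | CC(C)=CC=O | starting material
9 | (E)-triisopropyl[(3-methylbuta-1,3-dien-1-yl)oxy]silane | C=C(C)/C=C/O[Si](C(C)C)(C(C)C)C(C)C | intermediate
10 | Diels–Alder adduct: cis-fused 5-methyl-7-(triisopropylsilyloxy)-2,3,3a,4,7,7a-hexahydro-1H-inden-1-one bearing at C7a the 3-[N-Boc-N-(3-TBSO-propyl)amino]propyl chain; 7-OTIPS cis to C1, H-3a cis to the chain | CC(C)[Si](C(C)C)(C(C)C)O[C@H]1C=C(C)C[C@H]2CCC(=O)[C@]21CCCN(C(=O)OC(C)(C)C)CCCO[Si](C)(C)C(C)(C)C | intermediate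
11 | primary alcohol: as 10 with the chain ending in CH2OH | CC(C)[Si](C(C)C)(C(C)C)O[C@H]1C=C(C)C[C@H]2CCC(=O)[C@]21CCCN(C(=O)OC(C)(C)C)CCCO | intermediate
12 | keto aldehyde: as 10 with the chain ending in CHO | CC(C)[Si](C(C)C)(C(C)C)O[C@H]1C=C(C)C[C@H]2CCC(=O)[C@]21CCCN(C(=O)OC(C)(C)C)CCC=O | intermediate
13 | N-Boc tricyclic azonine: rings A/B/azonine closed, C3=C4 alkene with C2 cis to C12, C5 = CH2, 13-OTIPS, C14=C15 | CC(C)[Si](C(C)C)(C(C)C)O[C@H]1C=C(C)C[C@H]2CC/C3=C/CCN(C(=O)OC(C)(C)C)CCC[C@@]321 | intermediate
14 | allylic alcohol: as 13 with 13-OH | O[C@H]1C=C(C)C[C@H]2CC/C3=C/CCN(C(=O)OC(C)(C)C)CCC[C@@]321 | intermediate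
15 | 14,15-epoxy-13-ol, epoxide syn to 13-OH | O[C@H]1[C@H]4O[C@@]4(C)C[C@H]2CC/C3=C/CCN(C(=O)OC(C)(C)C)CCC[C@@]321 | intermediate
16 | cis-13,15-diol (15-OH tertiary, 15-Me trans to the hydroxyls) | O[C@H]1C[C@@](C)(O)C[C@H]2CC/C3=C/CCN(C(=O)OC(C)(C)C)CCC[C@@]321 | intermediate
17 | 13,15-diacetate | CC(=O)O[C@H]1C[C@@](C)(OC(C)=O)C[C@H]2CC/C3=C/CCN(C(=O)OC(C)(C)C)CCC[C@@]321 | intermediate
18 | 5-hydroxy-13,15-diacetate (allylic alcohol, both C5 epimers) | CC(=O)O[C@H]1C[C@@](C)(OC(C)=O)C[C@H]2CC(O)/C3=C/CCN(C(=O)OC(C)(C)C)CCC[C@@]321 | intermediate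
19 | N-Boc enone (N-Boc derivative of the target) | CC(=O)O[C@H]1C[C@@](C)(OC(C)=O)C[C@H]2CC(=O)/C3=C/CCN(C(=O)OC(C)(C)C)CCC[C@@]321 | intermediate
20 | N-(trimethylsilyloxycarbonyl) derivative of the target (silyl carbamate) | CC(=O)O[C@H]1C[C@@](C)(OC(C)=O)C[C@H]2CC(=O)/C3=C/CCN(C(=O)O[Si](C)(C)C)CCC[C@@]321 | intermediate
21 | CNP0120442.1: (7S,12S,13S,15S)-13,15-diacetoxy-3,4-didehydro keto amine (numbering as in the plan) | CC(=O)O[C@H]1C[C@@](C)(OC(C)=O)C[C@H]2CC(=O)/C3=C/CCNCCC[C@@]321 | target

**Summary**

Total step count: 15. Longest linear sequence: 13 steps (3 → 21 through steps 2, 3, 5–15; the same length from 1).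

Steps most likely to fail:

Step 5 (enantioselective Diels–Alder). The α-substituted enone may react sluggishly, the facial selectivity may be poor, or the silyl dienol ether may be lost by protodesilylation under the strong Lewis acid. The fallback sets out from 7 and replaces catalyst control by resolution. EtAlCl2-promoted (or high-pressure) cycloaddition with the acid-tolerant (E)-3-methylbuta-1,3-dien-1-yl acetate F1 should give the endo adduct as the racemic acetate F2. Lipase-mediated enantioselective hydrolysis in buffer should then give the 13-hydroxy ketone F3 of the required absolute configuration (or leave its acetate, which is then methanolysed). Silylation with TIPSOTf/2,6-lutidine comes back to the route at 10.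

Step 8 (McMurry ring closure). Intermolecular coupling, arrest at the pinacol stage, or β-elimination of the carbamate from the aldehyde may compete. The fallback sets out from alcohol 11 and closes the ring by phosphorus ylide olefination instead. Iodination (I2, PPh3, imidazole) gives the primary iodide F4, heating with PPh3 in MeCN gives the phosphonium iodide F5, and slow addition of F5 to KHMDS in THF at high dilution should close the azonine by intramolecular Wittig reaction on the C4 ketone, coming back at 13.

Step 13 (allylic oxidation). Oxidation may occur at the other allylic carbon (C2) or run on to over-oxidised products. The fallback sets out from 17 and installs the C5 oxygen by a stepwise selenium route. PhSeCl adds across C3=C4 with chloride at the tertiary C4, and loss of HCl towards C5 (pyridine) gives the allylic phenyl selenide F6 (SePh on C3, C4=C5). Oxidation with H2O2/pyridine triggers the selenoxide [2,3]-sigmatropic rearrangement, which places oxygen on C5 and restores C3=C4, coming back at 18.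

**Further compounds**

F1 | step 5 | (E)-3-methylbuta-1,3-dien-1-yl acetate | C=C(C)/C=C/OC(C)=O
F2 | step 5 | racemic endo Diels–Alder acetate (as 10 with 13-OAc in place of 13-OTIPS; racemate, one enantiomer drawn) | CC(=O)O[C@H]1C=C(C)C[C@H]2CCC(=O)[C@]21CCCN(C(=O)OC(C)(C)C)CCCO[Si](C)(C)C(C)(C)C
F3 | step 5 | resolved 13-hydroxy ketone (as 10 with 13-OH) | O[C@H]1C=C(C)C[C@H]2CCC(=O)[C@]21CCCN(C(=O)OC(C)(C)C)CCCO[Si](C)(C)C(C)(C)C
F4 | step 8 | primary iodide (as 11 with CH2I) | CC(C)[Si](C(C)C)(C(C)C)O[C@H]1C=C(C)C[C@H]2CCC(=O)[C@]21CCCN(C(=O)OC(C)(C)C)CCCI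
F5 | step 8 | triphenylphosphonium iodide of F4 | CC(C)[Si](C(C)C)(C(C)C)O[C@H]1C=C(C)C[C@H]2CCC(=O)[C@]21CCCN(C(=O)OC(C)(C)C)CCC[P+](c1ccccc1)(c1ccccc1)c1ccccc1.[I-]
F6 | step 13 | allylic phenyl selenide (SePh on C3, C4=C5, diacetate, N-Boc; C3 epimers) | CC(=O)O[C@H]1C[C@@](C)(OC(C)=O)C[C@H]2CC=C3C([Se]c4ccccc4)CCN(C(=O)OC(C)(C)C)CCC[C@@]321
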